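## Structural features

The target is a flavonol (chromen-4-one rings A and C, hydroxyls at C3, C5 and C7) whose C2 aryl group, ring B, is also the benzo ring of a 2,3-dihydro-1,4-benzodioxine (ring D). Ring D carries the hydroxymethyl carbon C9 on C10 and the 4-hydroxy-3-methoxyphenyl ring E on C11, with O4' bonded to C10 and O3' to C11. C10 and C11 are the only stereocentres: adjacent, both S, trans on ring D (positions 2 and 3 of the benzodioxine), and nothing in the flat, achiral flavonol can relay or repair them. The fragile point is the C11–O3' bond, a benzylic aryl ether para to the ring E oxygen: acid can open it through a quinone-methide-type cation, hydrogenolysis can cleave it, and strong base at C11–H can expel the O4' phenoxide. The free polyphenol with its 3-hydroxy enone is easily oxidised in base, so the phenols must stay masked until the end. The real difficulty is to join an enantiopure, regiodefined dioxane to a fully oxygenated chromenone and to place the C3 hydroxyl without harming ring D. The plan exploits the make-up of ring C: C4 lies between C4a and C3, and O1 bridges C8a and C2, so C4a/C8a can come from an ortho-iodophenol, C4 from carbon monoxide, and C3/C2 from a terminal alkyne already on ring B.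

## Logic of the disconnections

24 ⇒ 22. The three O–CH2Ph bonds and the O–Si bond at C9 are cut last. This keeps every phenol and the primary alcohol masked through the metal- and base-mediated steps. The forward step must spare the C11–O3' bond and the C2=C3 bond, so hydrogenolysis at one atmosphere is followed by dilute acid in the same operation (through 23).

22 ⇒ 19. The C3–O bond is cut, because the ring-forming step delivers C3 as C–H. The gain is that the alkyne partner needs no oxygen at that carbon. The forward step must functionalise C3 alone; C3–H is the only acidic sp2 C–H next to the carbonyl, so lithiation, borylation and oxidation (through 20 and 21) are used. This avoids a dioxirane in the main line.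

19 ⇒ 15 + 16 + 13. The C4a–C4, C4–C3 and O1–C2 bonds are cut together. Ring C disappears and the molecule falls into ring A (15), one carbon (16) and the chiral rings B, D and E (13); no stereocentre is involved. The forward step must insert 16 before the alkyne is transferred and must close the six-membered ring, not the five-membered one (through 17 and 18).

15 ⇒ 14. The C–I bond ortho to the free hydroxyl is cut. Both ortho positions of 14 are equivalent, so the only demand is ortho- over para-iodination and mono-iodination; no thallium or other toxic metal reagent is used.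

13 ⇒ 12 ⇒ 10 + 11. The C1'–C(sp) bond is cut, and before it the C–Si bond of the alkyne cap. This reduces the alkyne to an aryl bromide and 11. The forward coupling must engage an electron-rich aryl bromide under conditions mild enough for the silyl ether.

10 ⇒ 9. The O3'–C3' bond (oxygen to aromatic carbon) is cut. Because the bond is formed at the arene, C11 keeps its configuration, so the threo open chain maps directly onto the trans ring. The precursor is improved by using two different halogens: iodine at C3' for the copper step, bromine at C1' saved for the alkyne. The C9 hydroxyl must be masked, because a free primary alkoxide would close an isomeric dioxane.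

9 ⇒ 8 ⇒ 7. These are functional-group changes only: the silyl ether goes back to the diol, and the C9 alcohol to the imide carbonyl. The forward steps need a primary-selective silylation and a reduction that leaves the aryl halides alone.

7 ⇒ 3 + 4. The C10–C11 bond is cut. Both stereocentres arise in one auxiliary-controlled syn aldol. The (R)-auxiliary is required, since its syn adduct (2R,3S) has the relative and absolute configuration that becomes (10S,11S).

3 ⇒ 1 + 2. The O4'–CH2 bond is cut, which leads to purchasable 1 and 2 in a simple phenoxide alkylation. This fixes, by construction, that O4' sits on C10 and that the bromine is para to O4'.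

## Other disconnections considered

Alternative 1: The O4'–C10 bond of ring D is cut. In the forward step the C4' phenoxide of the open-chain aryl ether A2 attacks C10 from the back (6-exo-tet, inversion) and gives the bromobenzodioxane A1 with the C9 hydroxyl set free. In A2, C11 already carries O3' and C9–C10 is a terminal epoxide.
- In favour: the chirality comes from a catalytic asymmetric epoxidation, not a stoichiometric auxiliary, which is better in chirality economy than the chosen plan. The closure is a stereospecific SN2 at a non-benzylic carbon, and the exo mode is clearly preferred over 7-endo attack at C9. C9 appears as the alcohol without a reduction step.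
- Against: the C11–O3' ether must first be made by opening a benzylic epoxide with a phenol. That is a substitution at the most ionisable carbon, and its stereochemical fidelity depends on keeping ring E electron-poor (hence the pivalate). The oxygen must then be relayed from C10/C11 to C9/C10 by extra diol-to-epoxide steps, and the two catechol oxygens need temporary differentiation.
- Comparison: on structure the plans are equal, since both fix the O–C regiochemistry of ring D by construction. A1 corresponds to 10 with other protecting groups, so this alternative replaces only steps 1–5 and leaves the flavone assembly open. On mechanism, it closes ring D at sp3 carbon with inversion, whereas the chosen plan closes at the arene with retention after setting both centres in one C–C bond formation; the chosen plan should be the more predictable at C11. On step economy the two are about equal up to the bromide, with the alternative probably one or two steps longer.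

Alternative 2: The O3'–C11 bond is cut. In the forward step, anodic two-electron oxidation of the ring E phenol of A4 gives a para-quinone methide at C11. A4 has only the C10 stereocentre and a methylene at C11. The neighbouring O3' hydroxyl adds to the methide (6-exo-trig), ring E re-aromatises, and A3 results.
- In favour: the oxidant is the electrode, only one stereocentre has to be bought, and no halogen, copper or ring E protection is needed. For ring D this is better than the chosen plan in atom and protecting-group economy.
- Against: the trans configuration at C11 rests on substrate control in the addition to a planar quinone methide, not on a stereospecific event. The ring B phenol can compete for oxidation. A3 carries a methyl ester where the chosen ring C construction needs an alkyne, so about three further steps (ester to aldehyde to alkyne) and reprotection of the phenol would be needed.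
- Comparison: on structure the plans are equal in ring D regiochemistry, but the alternative is less secure at C11. On mechanism, a conformational preference is set against an auxiliary-controlled aldol with retentive closure. On step economy the alternative is shorter to the dioxane and longer from it, so no net gain is expected. It would be the better choice only if the ester were used directly in an acylation-based flavone synthesis.

Alternative 3: The C4a–C5 bond is cut, so ring A is made last. In the forward step, base converts the pyranone keto ester A6 into its extended dienolate. The C4a terminus attacks the ester carbonyl (6-exo-trig Claisen-type closure), and the ring tautomerises to the aromatic 5,7-dihydroxy pattern of A5.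
- In favour: the C3 oxygen is already in place as a benzyl ether, so no late C3 oxidation is needed, a clear advantage over step 10. No carbon monoxide and no iodination regiochemistry are involved, and the ring A phenols never need protection. The alternative is equal or better in safety and functional-group economy.
- Against: A6 is a polycarbonyl chain built linearly on the valuable chiral fragment, and each stage is prone to self-condensation. The dienolate is ambident (C8 against C4a, O- against C-acylation). Prolonged strong base acts close to C11–H.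
- Comparison: on structure, the alternative grows ring A on a finished ring C, while the chosen plan stitches ring C between two finished, stable fragments and is more convergent. On mechanism, the site of condensation is less predictable than the amine-directed closure of step 9. On step economy, the alternative is better after its key step (one deprotection operation) and worse before it (several more steps than the one-step preparation of 15). Neither plan touches the stereocentres, so they are equal there.

Key step: step 9

Assumption: 1, 2, 4, 11, 14 and 16 are taken as purchasable; if 2 had to be made it would come in one acylation from (R)-4-benzyl-1,3-oxazolidin-2-one and chloroacetyl chloride.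

## Route

Step 1
Reactants: 1 4-bromo-2-iodophenol; 2 (4R)-4-benzyl-3-(chloroacetyl)-1,3-oxazolidin-2-one
Product: 3 (4R)-4-benzyl-3-[(4-bromo-2-iodophenoxy)acetyl]-1,3-oxazolidin-2-one
Conditions: K2CO3, NaI (cat.), acetone, 25 → 45 °C
Reagents that add atoms: none
Why: Williamson ether synthesis; the phenoxide of 1 displaces chloride at the activated alpha-chloro imide carbon (iodide catalysis), carbonate is too weak to cleave the imide, and no stereocentre is touched.

Step 2
Reactants: 3 (4R)-4-benzyl-3-[(4-bromo-2-iodophenoxy)acetyl]-1,3-oxazolidin-2-one; 4 4-(benzyloxy)-3-methoxybenzaldehyde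
Product: 7 (4R)-4-benzyl-3-[(2R,3S)-3-[4-(benzyloxy)-3-methoxyphenyl]-2-(4-bromo-2-iodophenoxy)-3-hydroxypropanoyl]-1,3-oxazolidin-2-one, via dibutylboron Z-enolate 5 (not isolated), via dibutylboron aldolate 6 (not isolated)
Conditions: Bu2BOTf, i-Pr2NEt, CH2Cl2, −78 → 0 °C; 4, −78 → 0 °C; pH 7 buffer, MeOH, 30% aq H2O2, 0 °C
Reagents that add atoms: none
Why: Evans syn aldol; the Z-enolate 5 reacts through a closed chair (Zimmerman–Traxler) transition state on the face away from the benzyl group of the (R)-auxiliary, which sets C10 and C11 together as the syn (2R,3S) adduct, the threo arrangement that later becomes the trans dioxane.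

Step 3
Reactants: 7 (4R)-4-benzyl-3-[(2R,3S)-3-[4-(benzyloxy)-3-methoxyphenyl]-2-(4-bromo-2-iodophenoxy)-3-hydroxypropanoyl]-1,3-oxazolidin-2-one
Product: 8 (1S,2S)-1-[4-(benzyloxy)-3-methoxyphenyl]-2-(4-bromo-2-iodophenoxy)propane-1,3-diol
Conditions: LiBH4, THF, MeOH (1 equiv), 0 °C
Reagents that add atoms: none
Why: Reductive cleavage of the N-acyl oxazolidinone by LiBH4 at the exocyclic carbonyl frees C9 as the primary alcohol, returns the auxiliary and leaves both stereocentres and both aryl halides untouched (the descriptor at C10 changes from R to S only because the priorities change).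

Step 4
Reactants: 8 (1S,2S)-1-[4-(benzyloxy)-3-methoxyphenyl]-2-(4-bromo-2-iodophenoxy)propane-1,3-diol
Product: 9 (1S,2S)-1-[4-(benzyloxy)-3-methoxyphenyl]-2-(4-bromo-2-iodophenoxy)-3-[(tert-butyldimethylsilyl)oxy]propan-1-ol
Conditions: TBSCl, imidazole, CH2Cl2, 0 °C
Reagents that add atoms: tert-butyldimethylsilyl chloride, CC(C)(C)[Si](C)(C)Cl
Why: Selective silylation; the primary C9 hydroxyl reacts far faster than the hindered benzylic C11 hydroxyl, and masking C9 is needed because a free primary alkoxide would close an isomeric dioxane in step 5.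

Step 5
Reactants: 9 (1S,2S)-1-[4-(benzyloxy)-3-methoxyphenyl]-2-(4-bromo-2-iodophenoxy)-3-[(tert-butyldimethylsilyl)oxy]propan-1-ol
Product: 10 (2S,3S)-3-[4-(benzyloxy)-3-methoxyphenyl]-6-bromo-2-{[(tert-butyldimethylsilyl)oxy]methyl}-2,3-dihydro-1,4-benzodioxine
Conditions: CuI (10 mol %), 1,10-phenanthroline (20 mol %), Cs2CO3, toluene, 100 °C
Reagents that add atoms: none
Why: Ullmann-type intramolecular O-arylation; the C11 alkoxide binds monovalent copper, which inserts into the neighbouring C3'–I bond (iodide reacts well ahead of the para bromide) and forms the O3'–C3' bond, and because the bond is made at the arene C11 keeps its configuration, so the threo pair becomes the trans (2S,3S) ring.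

Step 6
Reactants: 10 (2S,3S)-3-[4-(benzyloxy)-3-methoxyphenyl]-6-bromo-2-{[(tert-butyldimethylsilyl)oxy]methyl}-2,3-dihydro-1,4-benzodioxine; 11 ethynyltrimethylsilane
Product: 12 (2S,3S)-3-[4-(benzyloxy)-3-methoxyphenyl]-2-{[(tert-butyldimethylsilyl)oxy]methyl}-6-[(trimethylsilyl)ethynyl]-2,3-dihydro-1,4-benzodioxine
Conditions: PdCl2(PhCN)2 (3 mol %), t-Bu3P·HBF4 (6 mol %), CuI (2 mol %), i-Pr2NH, 1,4-dioxane, 25 → 45 °C
Reagents that add atoms: none
Why: Sonogashira coupling; the bulky electron-rich phosphine allows oxidative addition into the electron-rich C1'–Br bond near room temperature, and the silyl cap on 11 prevents double coupling.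

Step 7
Reactants: 12 (2S,3S)-3-[4-(benzyloxy)-3-methoxyphenyl]-2-{[(tert-butyldimethylsilyl)oxy]methyl}-6-[(trimethylsilyl)ethynyl]-2,3-dihydro-1,4-benzodioxine
Product: 13 (2S,3S)-3-[4-(benzyloxy)-3-methoxyphenyl]-2-{[(tert-butyldimethylsilyl)oxy]methyl}-6-ethynyl-2,3-dihydro-1,4-benzodioxine
Conditions: K2CO3 (cat.), MeOH–THF, 25 °C
Reagents that add atoms: none
Why: Protodesilylation of the alkynyl C–Si bond by methoxide; the primary alkyl silyl ether and the benzyl ethers are inert to K2CO3 in methanol at room temperature.

Step 8
Reactants: 14 3,5-bis(benzyloxy)phenol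
Product: 15 3,5-bis(benzyloxy)-2-iodophenol
Conditions: N-iodosuccinimide (1.0 equiv), CH2Cl2, −20 → 0 °C, dark
Reagents that add atoms: N-iodosuccinimide, O=C1CCC(=O)N1I
Why: Electrophilic aromatic iodination; C2 and C6 of 14 are equivalent, each ortho to the hydroxyl and para to a benzyloxy group, and less hindered than C4 between two benzyloxy groups, so one equivalent of reagent at low temperature should favour mono-iodination at C2.

Step 9
Reactants: 15 3,5-bis(benzyloxy)-2-iodophenol; 13 (2S,3S)-3-[4-(benzyloxy)-3-methoxyphenyl]-2-{[(tert-butyldimethylsilyl)oxy]methyl}-6-ethynyl-2,3-dihydro-1,4-benzodioxine; 16 carbon monoxide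
Product: 19 5,7-bis(benzyloxy)-2-[(2S,3S)-3-[4-(benzyloxy)-3-methoxyphenyl]-2-{[(tert-butyldimethylsilyl)oxy]methyl}-2,3-dihydro-1,4-benzodioxin-6-yl]-4H-chromen-4-one, via ortho-hydroxyaryl ynone 17 (not isolated), via diethylamino enone 18 (not isolated)
Conditions: CO (1 atm, balloon), PdCl2(PPh3)2 (5 mol %), Et2NH, DMF, 60 °C
Reagents that add atoms: none
Why: This is a carbonylative Sonogashira coupling followed by amine-mediated cyclisation, the established palladium-catalysed three-component route from 2-iodophenols, carbon monoxide and terminal alkynes to flavones. Zerovalent palladium formed from PdCl2(PPh3)2 inserts into the C4a–I bond of 15, 16 inserts to give the aroyl palladium species, and alkynyl transfer from 13 with amine as base, then reductive elimination, forms C4a–C4 and C4–C3 in ynone 17. Diethylamine adds to C2 of 17 to give enaminone 18, and the C8a hydroxyl replaces the amine at C2 by addition–elimination, which forms O1–C2 and closes ring C in a 6-endo sense (6-endo-dig with respect to the ynone, carried out as a 6-endo-trig addition–elimination). No stereocentre is formed, and C10 and C11 are remote from every reacting atom and meet only a secondary amine at 60 °C. Three selectivities are needed: insertion of 16 before alkynyl transfer (secured by leaving out copper and by the electron-rich aryl palladium species, which takes up carbon monoxide quickly), alkynyl transfer ahead of amide formation with diethylamine, and six- over five-membered closure. The last is secured by the amine pathway, because in 18 only C2 is electrophilic, so the aurone that would arise from attack at C3 cannot form. Regiochemistry in ring A is fixed by the substrate, since only the C8a oxygen of 15 is free and the other ortho oxygen is a benzyl ether that becomes the C5 substituent.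

Step 10
Reactants: 19 5,7-bis(benzyloxy)-2-[(2S,3S)-3-[4-(benzyloxy)-3-methoxyphenyl]-2-{[(tert-butyldimethylsilyl)oxy]methyl}-2,3-dihydro-1,4-benzodioxin-6-yl]-4H-chromen-4-one
Product: 22 5,7-bis(benzyloxy)-2-[(2S,3S)-3-[4-(benzyloxy)-3-methoxyphenyl]-2-{[(tert-butyldimethylsilyl)oxy]methyl}-2,3-dihydro-1,4-benzodioxin-6-yl]-3-hydroxy-4H-chromen-4-one, via 3-lithioflavone 20 (not isolated), via dimethyl flavon-3-ylboronate 21 (not isolated)
Conditions: LDA (LiN(i-Pr)2), THF, −78 °C; B(OMe)3, −78 → 0 °C; AcOH, 30% aq H2O2, 0 → 25 °C
Reagents that add atoms: hydrogen peroxide, OO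
Why: Lithiation–borylation–oxidation, a known route from flavones to flavonols; LDA removes the vinylic C3 proton next to the C4 carbonyl, 20 is trapped as boronate 21 and the C–B bond is oxidised to C–O, while the benzyl ethers, the silyl ether and the dioxane C–H bonds are far less acidic at −78 °C.

Step 11
Reactants: 22 5,7-bis(benzyloxy)-2-[(2S,3S)-3-[4-(benzyloxy)-3-methoxyphenyl]-2-{[(tert-butyldimethylsilyl)oxy]methyl}-2,3-dihydro-1,4-benzodioxin-6-yl]-3-hydroxy-4H-chromen-4-one
Product: 24 2,3-dehydrosilybin B, via silyl ether triphenol 23 (not isolated)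
Conditions: H2 (1 atm), Pd/C (10 wt %), THF–MeOH, 25 °C; filter; HCl (0.1 M in MeOH), 0 → 25 °C
Reagents that add atoms: none
Why: Hydrogenolysis of the three benzyl aryl ethers over palladium on carbon (primary benzylic C–O bonds cleave much faster than the ring-bound secondary C11–O3' bond or the tetrasubstituted C2=C3 bond), then, after removal of the catalyst, acid methanolysis of the primary silyl ether in the same solution; neither stage touches C10 or C11.

## Compound list

1 | 4-bromo-2-iodophenol | Oc1ccc(Br)cc1I | starting material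
2 | (4R)-4-benzyl-3-(chloroacetyl)-1,3-oxazolidin-2-one | O=C(CCl)N1[C@H](Cc2ccccc2)COC1=O | starting material
3 | (4R)-4-benzyl-3-[(4-bromo-2-iodophenoxy)acetyl]-1,3-oxazolidin-2-one | O=C(COc1ccc(Br)cc1I)N1[C@H](Cc2ccccc2)COC1=O | intermediate
4 | 4-(benzyloxy)-3-methoxybenzaldehyde (O-benzylvanillin) | COc1cc(C=O)ccc1OCc1ccccc1 | starting material
5 | dibutylboron (Z)-enolate of 3 (formed in the flask) | CCCCB(CCCC)O/C(=C\Oc1ccc(Br)cc1I)N1[C@H](Cc2ccccc2)COC1=O | intermediate
6 | O-dibutylboryl aldolate of 7 (formed in the flask) | COc1cc([C@H](OB(CCCC)CCCC)[C@@H](Oc2ccc(Br)cc2I)C(=O)N2[C@H](Cc3ccccc3)COC2=O)ccc1OCc1ccccc1 | intermediate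
7 | (4R)-4-benzyl-3-[(2R,3S)-3-[4-(benzyloxy)-3-methoxyphenyl]-2-(4-bromo-2-iodophenoxy)-3-hydroxypropanoyl]-1,3-oxazolidin-2-one | COc1cc([C@H](O)[C@@H](Oc2ccc(Br)cc2I)C(=O)N2[C@H](Cc3ccccc3)COC2=O)ccc1OCc1ccccc1 | intermediate
8 | (1S,2S)-1-[4-(benzyloxy)-3-methoxyphenyl]-2-(4-bromo-2-iodophenoxy)propane-1,3-diol | COc1cc([C@H](O)[C@H](CO)Oc2ccc(Br)cc2I)ccc1OCc1ccccc1 | intermediate
9 | (1S,2S)-1-[4-(benzyloxy)-3-methoxyphenyl]-2-(4-bromo-2-iodophenoxy)-3-[(tert-butyldimethylsilyl)oxy]propan-1-ol | COc1cc([C@H](O)[C@H](CO[Si](C)(C)C(C)(C)C)Oc2ccc(Br)cc2I)ccc1OCc1ccccc1 | intermediate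
10 | (2S,3S)-3-[4-(benzyloxy)-3-methoxyphenyl]-6-bromo-2-{[(tert-butyldimethylsilyl)oxy]methyl}-2,3-dihydro-1,4-benzodioxine | COc1cc([C@@H]2Oc3cc(Br)ccc3O[C@H]2CO[Si](C)(C)C(C)(C)C)ccc1OCc1ccccc1 | intermediate
11 | ethynyltrimethylsilane | C#C[Si](C)(C)C | starting material
12 | (2S,3S)-3-[4-(benzyloxy)-3-methoxyphenyl]-2-{[(tert-butyldimethylsilyl)oxy]methyl}-6-[(trimethylsilyl)ethynyl]-2,3-dihydro-1,4-benzodioxine | COc1cc([C@@H]2Oc3cc(C#C[Si](C)(C)C)ccc3O[C@H]2CO[Si](C)(C)C(C)(C)C)ccc1OCc1ccccc1 | intermediate
13 | (2S,3S)-3-[4-(benzyloxy)-3-methoxyphenyl]-2-{[(tert-butyldimethylsilyl)oxy]methyl}-6-ethynyl-2,3-dihydro-1,4-benzodioxine | COc1cc([C@@H]2Oc3cc(C#C)ccc3O[C@H]2CO[Si](C)(C)C(C)(C)C)ccc1OCc1ccccc1 | intermediate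
14 | 3,5-bis(benzyloxy)phenol | Oc1cc(OCc2ccccc2)cc(OCc2ccccc2)c1 | starting material
15 | 3,5-bis(benzyloxy)-2-iodophenol | Oc1cc(OCc2ccccc2)cc(OCc2ccccc2)c1I | intermediate
16 | carbon monoxide | [C-]#[O+] | starting material
17 | 1-[2,4-bis(benzyloxy)-6-hydroxyphenyl]-3-[(2S,3S)-3-[4-(benzyloxy)-3-methoxyphenyl]-2-{[(tert-butyldimethylsilyl)oxy]methyl}-2,3-dihydro-1,4-benzodioxin-6-yl]prop-2-yn-1-one (formed in the flask) | COc1cc([C@@H]2Oc3cc(C#CC(=O)c4c(O)cc(OCc5ccccc5)cc4OCc4ccccc4)ccc3O[C@H]2CO[Si](C)(C)C(C)(C)C)ccc1OCc1ccccc1 | intermediate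
18 | (E)-1-[2,4-bis(benzyloxy)-6-hydroxyphenyl]-3-(diethylamino)-3-[(2S,3S)-3-[4-(benzyloxy)-3-methoxyphenyl]-2-{[(tert-butyldimethylsilyl)oxy]methyl}-2,3-dihydro-1,4-benzodioxin-6-yl]prop-2-en-1-one (formed in the flask; either alkene geometry can close) | COc1cc([C@@H]2Oc3cc(/C(N(CC)CC)=C\C(=O)c4c(O)cc(OCc5ccccc5)cc4OCc4ccccc4)ccc3O[C@H]2CO[Si](C)(C)C(C)(C)C)ccc1OCc1ccccc1 | intermediate
19 | 5,7-bis(benzyloxy)-2-[(2S,3S)-3-[4-(benzyloxy)-3-methoxyphenyl]-2-{[(tert-butyldimethylsilyl)oxy]methyl}-2,3-dihydro-1,4-benzodioxin-6-yl]-4H-chromen-4-one | COc1cc([C@@H]2Oc3cc(-c4cc(=O)c5c(OCc6ccccc6)cc(OCc6ccccc6)cc5o4)ccc3O[C@H]2CO[Si](C)(C)C(C)(C)C)ccc1OCc1ccccc1 | intermediate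
20 | 3-lithio derivative of 19 (formed in the flask) | COc1cc([C@@H]2Oc3cc(-c4oc5cc(OCc6ccccc6)cc(OCc6ccccc6)c5c(=O)c4[Li])ccc3O[C@H]2CO[Si](C)(C)C(C)(C)C)ccc1OCc1ccccc1 | intermediate
21 | dimethyl boronate at C3 of 19 (formed in the flask) | COc1cc([C@@H]2Oc3cc(-c4oc5cc(OCc6ccccc6)cc(OCc6ccccc6)c5c(=O)c4B(OC)OC)ccc3O[C@H]2CO[Si](C)(C)C(C)(C)C)ccc1OCc1ccccc1 | intermediate
22 | 5,7-bis(benzyloxy)-2-[(2S,3S)-3-[4-(benzyloxy)-3-methoxyphenyl]-2-{[(tert-butyldimethylsilyl)oxy]methyl}-2,3-dihydro-1,4-benzodioxin-6-yl]-3-hydroxy-4H-chromen-4-one | COc1cc([C@@H]2Oc3cc(-c4oc5cc(OCc6ccccc6)cc(OCc6ccccc6)c5c(=O)c4O)ccc3O[C@H]2CO[Si](C)(C)C(C)(C)C)ccc1OCc1ccccc1 | intermediate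
23 | 2-[(2S,3S)-2-{[(tert-butyldimethylsilyl)oxy]methyl}-3-(4-hydroxy-3-methoxyphenyl)-2,3-dihydro-1,4-benzodioxin-6-yl]-3,5,7-trihydroxy-4H-chromen-4-one (formed in the flask) | COc1cc([C@@H]2Oc3cc(-c4oc5cc(O)cc(O)c5c(=O)c4O)ccc3O[C@H]2CO[Si](C)(C)C(C)(C)C)ccc1O | intermediate
24 | 2,3-dehydrosilybin B: 3,5,7-trihydroxy-2-[(2S,3S)-3-(4-hydroxy-3-methoxyphenyl)-2-(hydroxymethyl)-2,3-dihydro-1,4-benzodioxin-6-yl]-4H-chromen-4-one | COc1cc([C@@H]2Oc3cc(-c4oc5cc(O)cc(O)c5c(=O)c4O)ccc3O[C@H]2CO)ccc1O | target

## Step count and least certain steps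

Total: 11 steps. Longest linear sequence: 10 steps (steps 1–7, 9, 10, 11); step 8 is a one-step side branch.

Step 9 (key step). The aroyl palladium intermediate may be captured by diethylamine (amide formation), or the alkyne may be transferred before carbon monoxide inserts, giving direct coupling and closure to a 2-arylbenzofuran. Both are helped by the hindered, doubly ortho-substituted aryl iodide and by the low gas pressure. The fallback avoids both the gas and the alkyne, sets out from 10 and returns at 19. Bromine–lithium exchange on 10 (n-BuLi, THF, −78 °C) and quenching with DMF would give (2S,3S)-3-[4-(benzyloxy)-3-methoxyphenyl]-2-{[(tert-butyldimethylsilyl)oxy]methyl}-2,3-dihydro-1,4-benzodioxine-6-carbaldehyde F1. Claisen–Schmidt condensation with purchased 1-[2,4-bis(benzyloxy)-6-hydroxyphenyl]ethanone (KOH, EtOH–THF) would give (E)-1-[2,4-bis(benzyloxy)-6-hydroxyphenyl]-3-[(2S,3S)-3-[4-(benzyloxy)-3-methoxyphenyl]-2-{[(tert-butyldimethylsilyl)oxy]methyl}-2,3-dihydro-1,4-benzodioxin-6-yl]prop-2-en-1-one F2. Oxidative cyclisation (cat. I2, DMSO, 120 °C) would then form O1–C2 and give 19.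

Step 10. Metalation may be incomplete or unselective. Deprotonation at C11 would be followed by loss of the O4' phenoxide and opening of ring D, or the lithiated flavone may add to a second flavone carbonyl, because the C3 anion is formed next to several weakly acidic C–H bonds. The fallback is oxidative, not basic, sets out from 19 and returns at 22. Epoxidation of C2=C3 with dimethyldioxirane (from KHSO5 and acetone, dilute acetone solution, 0 → 25 °C) would give the 2,3-epoxide of 19 F3. Acid-catalysed opening (cat. TsOH, CH2Cl2), assisted by O1 at C2 with loss of the C3 proton, would give 22.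

Step 8. Iodination may occur para to the hydroxyl (C4), or a second iodine may enter, because all three free ring positions are activated by three oxygens. The fallback fixes the site by directed metalation, sets out from 14 and returns at 15. Carbamoylation (ClC(O)NEt2, K2CO3, MeCN) would give 3,5-bis(benzyloxy)phenyl diethylcarbamate F4. Lithiation between the carbamate and the neighbouring benzyloxy group (s-BuLi, TMEDA, THF, −78 °C) and an I2 quench would give 3,5-bis(benzyloxy)-2-iodophenyl diethylcarbamate F5. Hydrolysis (NaOH, EtOH–H2O, reflux) would give 15.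

Step 5. The silyl group may migrate from the C9 oxygen to the C11 oxygen under carbonate at 100 °C, followed by closure through the primary oxygen to the isomeric dioxane; protodehalogenation is a second risk. The fallback closes the ring at the sp3 carbon, sets out from 9 and returns at 10. Iodine–magnesium exchange (i-PrMgCl·LiCl, 2 equiv, THF, −20 °C, bromide untouched), B(OMe)3 and oxidation (H2O2, NaOH) would give 5-bromo-2-{[(1S,2S)-1-[4-(benzyloxy)-3-methoxyphenyl]-3-[(tert-butyldimethylsilyl)oxy]-1-hydroxypropan-2-yl]oxy}phenol F6. Mild acid (cat. camphorsulfonic acid, CH2Cl2, 0 °C) would ionise the para-benzyloxy benzylic alcohol, and the C3' phenol should trap the cation to give the more stable trans ring, with C10 untouched, as 10.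

Step 11. Once the para-hydroxyl of ring E is free, the acid stage may ionise the C11–O3' bond (quinone methide formation), leading to methanolysis or epimerisation at C11. Prolonged contact with hydrogen and catalyst may also start slow over-reduction. The fallback removes silicon with fluoride while the phenols are still benzylated, sets out from 22 and returns at 24. Bu4NF buffered with AcOH (THF, 0 °C) would give 5,7-bis(benzyloxy)-2-[(2S,3S)-3-[4-(benzyloxy)-3-methoxyphenyl]-2-(hydroxymethyl)-2,3-dihydro-1,4-benzodioxin-6-yl]-3-hydroxy-4H-chromen-4-one F7. Hydrogenolysis (H2, Pd/C (10 wt %), THF–EtOAc, 25 °C), stopped at three equivalents of hydrogen, would give 24.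

## Further compounds

F1 | step 9 | (2S,3S)-3-[4-(benzyloxy)-3-methoxyphenyl]-2-{[(tert-butyldimethylsilyl)oxy]methyl}-2,3-dihydro-1,4-benzodioxine-6-carbaldehyde | COc1cc([C@@H]2Oc3cc(C=O)ccc3O[C@H]2CO[Si](C)(C)C(C)(C)C)ccc1OCc1ccccc1
F2 | step 9 | (E)-1-[2,4-bis(benzyloxy)-6-hydroxyphenyl]-3-[(2S,3S)-3-[4-(benzyloxy)-3-methoxyphenyl]-2-{[(tert-butyldimethylsilyl)oxy]methyl}-2,3-dihydro-1,4-benzodioxin-6-yl]prop-2-en-1-one | COc1cc([C@@H]2Oc3cc(/C=C/C(=O)c4c(O)cc(OCc5ccccc5)cc4OCc4ccccc4)ccc3O[C@H]2CO[Si](C)(C)C(C)(C)C)ccc1OCc1ccccc1
F3 | step 10 | 2,3-epoxide of 19 (epoxide on either face; dioxane centres 2S,3S) | COc1cc([C@@H]2Oc3cc(C45OC4C(=O)c4c(OCc6ccccc6)cc(OCc6ccccc6)cc4O5)ccc3O[C@H]2CO[Si](C)(C)C(C)(C)C)ccc1OCc1ccccc1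
F4 | step 8 | 3,5-bis(benzyloxy)phenyl diethylcarbamate | CCN(CC)C(=O)Oc1cc(OCc2ccccc2)cc(OCc2ccccc2)c1
F5 | step 8 | 3,5-bis(benzyloxy)-2-iodophenyl diethylcarbamate | CCN(CC)C(=O)Oc1cc(OCc2ccccc2)cc(OCc2ccccc2)c1I
F6 | step 5 | 5-bromo-2-{[(1S,2S)-1-[4-(benzyloxy)-3-methoxyphenyl]-3-[(tert-butyldimethylsilyl)oxy]-1-hydroxypropan-2-yl]oxy}phenol | COc1cc([C@H](O)[C@H](CO[Si](C)(C)C(C)(C)C)Oc2ccc(Br)cc2O)ccc1OCc1ccccc1
F7 | step 11 | 5,7-bis(benzyloxy)-2-[(2S,3S)-3-[4-(benzyloxy)-3-methoxyphenyl]-2-(hydroxymethyl)-2,3-dihydro-1,4-benzodioxin-6-yl]-3-hydroxy-4H-chromen-4-one | COc1cc([C@@H]2Oc3cc(-c4oc5cc(OCc6ccccc6)cc(OCc6ccccc6)c5c(=O)c4O)ccc3O[C@H]2CO)ccc1OCc1ccccc1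
A1 | alternative 1 | 4-[(2S,3S)-7-bromo-3-(hydroxymethyl)-2,3-dihydro-1,4-benzodioxin-2-yl]-2-methoxyphenyl pivalate | COc1cc([C@@H]2Oc3cc(Br)ccc3O[C@H]2CO)ccc1OC(=O)C(C)(C)C
A2 | alternative 1 | 4-[(S)-(5-bromo-2-hydroxyphenoxy)[(2R)-oxiran-2-yl]methyl]-2-methoxyphenyl pivalate | COc1cc([C@H](Oc2cc(Br)ccc2O)[C@H]2CO2)ccc1OC(=O)C(C)(C)C
A3 | alternative 2 | methyl (2S,3S)-2-{[(tert-butyldimethylsilyl)oxy]methyl}-3-(4-hydroxy-3-methoxyphenyl)-2,3-dihydro-1,4-benzodioxine-6-carboxylate | COc1cc([C@@H]2Oc3cc(C(=O)OC)ccc3O[C@H]2CO[Si](C)(C)C(C)(C)C)ccc1O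
A4 | alternative 2 | methyl 4-{[(2R)-1-[(tert-butyldimethylsilyl)oxy]-3-(4-hydroxy-3-methoxyphenyl)propan-2-yl]oxy}-3-hydroxybenzoate | COc1cc(C[C@H](CO[Si](C)(C)C(C)(C)C)Oc2ccc(C(=O)OC)cc2O)ccc1O
A5 | alternative 3 | 3-(benzyloxy)-2-[(2S,3S)-3-[4-(benzyloxy)-3-methoxyphenyl]-2-{[(tert-butyldimethylsilyl)oxy]methyl}-2,3-dihydro-1,4-benzodioxin-6-yl]-5,7-dihydroxy-4H-chromen-4-one | COc1cc([C@@H]2Oc3cc(-c4oc5cc(O)cc(O)c5c(=O)c4OCc4ccccc4)ccc3O[C@H]2CO[Si](C)(C)C(C)(C)C)ccc1OCc1ccccc1
A6 | alternative 3 | methyl 4-{5-(benzyloxy)-6-[(2S,3S)-3-[4-(benzyloxy)-3-methoxyphenyl]-2-{[(tert-butyldimethylsilyl)oxy]methyl}-2,3-dihydro-1,4-benzodioxin-6-yl]-4-oxo-4H-pyran-2-yl}-3-oxobutanoate | COc1cc([C@@H]2Oc3cc(-c4oc(CC(=O)CC(=O)OC)cc(=O)c4OCc4ccccc4)ccc3O[C@H]2CO[Si](C)(C)C(C)(C)C)ccc1OCc1ccccc1
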